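**Assumption:** the target has no stereocentre (achiral flavone), so no stereocontrol is needed; it is made as the free bis(hydrogen sulfate) exactly as drawn, by way of its stable dipotassium salt.

## Retrosynthetic overview

1. Target 14 ⇐ dipotassium salt 13 ⇐ hydrogenolysis of three benzyl ethers ⇐ bis-O-sulfation of 5,7,4'-tri-O-benzylquercetin 10, in which only 3-OH and 3'-OH are free.
2. 10 ⇐ 3'-O-MOM flavonol 9 ⇐ Algar–Flynn–Oyamada oxidative cyclisation of 2'-hydroxychalcone 7. Rings A and B are bought; the pyranone ring C is the only ring formed, and it is formed last.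
3. Chalcone 7 ⇐ intermolecular Claisen–Schmidt aldol condensation (Cα–Cβ bond) of acetophenone 2 with aldehyde 5.
4. 2 ⇐ 2',4',6'-trihydroxyacetophenone by double O-benzylation; 5 ⇐ 3,4-dihydroxybenzaldehyde by 4-O-benzylation, then 3-O-MOM.

## Route

Step 1
Reactants: 1 1-(2,4,6-trihydroxyphenyl)ethanone (2',4',6'-trihydroxyacetophenone)
Product: 2 1-[2,4-bis(benzyloxy)-6-hydroxyphenyl]ethanone
Conditions: BnBr (2.1 equiv), K2CO3 (2.2 equiv), DMF, 0 °C → rt, 16 h
Reagents that add atoms: benzyl bromide, BrCc1ccccc1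
Why: Williamson ether synthesis in which the para-OH and one ortho-OH are alkylated while the remaining ortho-OH, hydrogen-bonded to the ketone, stays free; no stereocentre is formed.

Step 2
Reactants: 3 3,4-dihydroxybenzaldehyde
Product: 4 4-(benzyloxy)-3-hydroxybenzaldehyde
Conditions: BnBr (1.05 equiv), NaHCO3 (1.5 equiv), DMF, 40 °C, 20 h
Reagents that add atoms: benzyl bromide, BrCc1ccccc1
Why: Regioselective Williamson etherification, because bicarbonate ionises only the more acidic 4-OH para to the formyl group.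

Step 3
Reactants: 4 4-(benzyloxy)-3-hydroxybenzaldehyde
Product: 5 4-(benzyloxy)-3-(methoxymethoxy)benzaldehyde
Conditions: MOMCl (1.5 equiv), K2CO3 (2.0 equiv), acetone, 0 °C → rt, 6 h
Reagents that add atoms: chloromethyl methyl ether, COCCl
Why: O-alkylation of the phenoxide (MOM acetal protection) gives a group that survives the basic aldol and peroxide steps and is later removed by mild acid without touching benzyl ethers.

Step 4
Reactants: 2 1-[2,4-bis(benzyloxy)-6-hydroxyphenyl]ethanone; 5 4-(benzyloxy)-3-(methoxymethoxy)benzaldehyde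
Product: 7 (2E)-1-[2,4-bis(benzyloxy)-6-hydroxyphenyl]-3-[4-(benzyloxy)-3-(methoxymethoxy)phenyl]prop-2-en-1-one, via aldol adduct 6 (not isolated)
Conditions: 50% aq. KOH (10 equiv), EtOH–THF 3:1, rt, 36 h; then cold 1 M HCl to pH 5
Reagents that add atoms: none
Why: Claisen–Schmidt (crossed aldol) condensation between the only enolisable partner and a non-enolisable aldehyde; the racemic carbinol centre of 6 is lost in the E1cB dehydration, which gives the thermodynamic E-enone.

Step 5
Reactants: 7 (2E)-1-[2,4-bis(benzyloxy)-6-hydroxyphenyl]-3-[4-(benzyloxy)-3-(methoxymethoxy)phenyl]prop-2-en-1-one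
Product: 9 5,7-bis(benzyloxy)-2-[4-(benzyloxy)-3-(methoxymethoxy)phenyl]-3-hydroxy-4H-chromen-4-one, via trans-dihydroflavonol 8 (not isolated)
Conditions: 30% aq. H2O2 (6 equiv), 2 M aq. NaOH (6 equiv), MeOH–THF, 0 °C → rt, 12 h
Reagents that add atoms: hydrogen peroxide, OO
Why: Algar–Flynn–Oyamada oxidative cyclisation, with the electron-rich 4-alkoxyaryl ring and low temperature favouring attack of the phenoxide at the benzylic carbon (six-membered ring, not aurone); the two racemic centres of 8 are erased by further oxidation to the flavonol.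

Step 6
Reactants: 9 5,7-bis(benzyloxy)-2-[4-(benzyloxy)-3-(methoxymethoxy)phenyl]-3-hydroxy-4H-chromen-4-one
Product: 10 5,7-bis(benzyloxy)-2-[4-(benzyloxy)-3-hydroxyphenyl]-3-hydroxy-4H-chromen-4-one (5,7,4'-tri-O-benzylquercetin)
Conditions: 2 M HCl in MeOH–THF 1:1, 45 °C, 3 h
Reagents that add atoms: none
Why: Acid-catalysed transacetalisation cleaves only the MOM acetal, since benzyl ethers and the flavonol are stable to dilute methanolic HCl.

Step 7
Reactants: 10 5,7-bis(benzyloxy)-2-[4-(benzyloxy)-3-hydroxyphenyl]-3-hydroxy-4H-chromen-4-one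
Product: 12 dipotassium 5,7,4'-tri-O-benzylquercetin 3,3'-bis(sulfate), via bis(pyridinium) sulfate salt 11 (not isolated)
Conditions: SO3·pyridine (8 equiv), pyridine, 60 °C, 14 h; then KOH/MeOH, 0 °C, to pH 8–9; C18 (H2O → MeOH)
Reagents that add atoms: sulfur trioxide–pyridine complex, O=S(=O)([O-])[n+]1ccccc1; potassium hydroxide, [K+].[OH-]
Why: O-sulfation with an SO3–amine complex can occur only at the two free hydroxyls (3-OH and 3'-OH), and cation exchange to potassium gives a base-stable, isolable salt.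

Step 8
Reactants: 12 dipotassium 5,7,4'-tri-O-benzylquercetin 3,3'-bis(sulfate)
Product: 13 dipotassium quercetin 3,3'-bis(sulfate)
Conditions: H2 (1 atm), 10% Pd/C, MeOH–H2O 4:1, rt, 4 h (monitor, stop at completion)
Reagents that add atoms: none
Why: Catalytic hydrogenolysis removes the three O-benzyl groups under neutral conditions, which the aryl sulfate salts and the flavonol C2=C3 bond tolerate.

Step 9
Reactants: 13 dipotassium quercetin 3,3'-bis(sulfate)
Product: 14 quercetin 3,3'-bissulfate (free acid, target)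
Conditions: 1.0 M aq. HCl (2.0 equiv), H2O, 0 °C; C18 cartridge (cold H2O, then MeOH–H2O); freeze-dry at once, store at −20 °C
Reagents that add atoms: none
Why: Simple protonation (salt metathesis) of the sulfate monoester salt, kept cold and brief because the free aryl hydrogen sulfate, the 3-sulfate in particular, hydrolyses under acid.

## Compound list

1 | 1-(2,4,6-trihydroxyphenyl)ethanone | CC(=O)c1c(O)cc(O)cc1O | starting material
2 | 1-[2,4-bis(benzyloxy)-6-hydroxyphenyl]ethanone | CC(=O)c1c(O)cc(OCc2ccccc2)cc1OCc1ccccc1 | intermediate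
3 | 3,4-dihydroxybenzaldehyde | O=Cc1ccc(O)c(O)c1 | starting material
4 | 4-(benzyloxy)-3-hydroxybenzaldehyde | O=Cc1ccc(OCc2ccccc2)c(O)c1 | intermediate
5 | 4-(benzyloxy)-3-(methoxymethoxy)benzaldehyde | COCOc1cc(C=O)ccc1OCc1ccccc1 | intermediate
6 | 1-[2,4-bis(benzyloxy)-6-hydroxyphenyl]-3-[4-(benzyloxy)-3-(methoxymethoxy)phenyl]-3-hydroxypropan-1-one (racemic aldol adduct) | COCOc1cc(C(O)CC(=O)c2c(O)cc(OCc3ccccc3)cc2OCc2ccccc2)ccc1OCc1ccccc1 | intermediate (not isolated)
7 | (2E)-1-[2,4-bis(benzyloxy)-6-hydroxyphenyl]-3-[4-(benzyloxy)-3-(methoxymethoxy)phenyl]prop-2-en-1-one | COCOc1cc(/C=C/C(=O)c2c(O)cc(OCc3ccccc3)cc2OCc2ccccc2)ccc1OCc1ccccc1 | intermediate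
8 | trans-5,7-bis(benzyloxy)-2-[4-(benzyloxy)-3-(methoxymethoxy)phenyl]-3-hydroxychroman-4-one (racemic; the 2R,3R enantiomer is drawn) | COCOc1cc([C@@H]2[C@H](C(=O)c3c(OCc4ccccc4)cc(OCc4ccccc4)cc3O2)O)ccc1OCc1ccccc1 | intermediate (not isolated)
9 | 5,7-bis(benzyloxy)-2-[4-(benzyloxy)-3-(methoxymethoxy)phenyl]-3-hydroxy-4H-chromen-4-one | COCOc1cc(-c2oc3cc(OCc4ccccc4)cc(OCc4ccccc4)c3c(=O)c2O)ccc1OCc1ccccc1 | intermediate
10 | 5,7-bis(benzyloxy)-2-[4-(benzyloxy)-3-hydroxyphenyl]-3-hydroxy-4H-chromen-4-one | O=c1c(O)c(-c2ccc(OCc3ccccc3)c(O)c2)oc2cc(OCc3ccccc3)cc(OCc3ccccc3)c12 | intermediate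
11 | bis(pyridinium) 5,7,4'-tri-O-benzylquercetin 3,3'-bis(sulfate) | O=c1c(OS(=O)(=O)[O-])c(-c2ccc(OCc3ccccc3)c(OS(=O)(=O)[O-])c2)oc2cc(OCc3ccccc3)cc(OCc3ccccc3)c12.c1cc[nH+]cc1.c1cc[nH+]cc1 | intermediate (not isolated)
12 | dipotassium 5,7,4'-tri-O-benzylquercetin 3,3'-bis(sulfate) | O=c1c(OS(=O)(=O)[O-])c(-c2ccc(OCc3ccccc3)c(OS(=O)(=O)[O-])c2)oc2cc(OCc3ccccc3)cc(OCc3ccccc3)c12.[K+].[K+] | intermediate
13 | dipotassium quercetin 3,3'-bis(sulfate) | O=c1c(OS(=O)(=O)[O-])c(-c2ccc(O)c(OS(=O)(=O)[O-])c2)oc2cc(O)cc(O)c12.[K+].[K+] | intermediate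
14 | quercetin 3,3'-bissulfate | O=c1c(OS(=O)(=O)O)c(-c2ccc(O)c(OS(=O)(=O)O)c2)oc2cc(O)cc(O)c12 | target

## Summary

Total step count: 9.
Longest linear sequence: 8 steps (3 → 4 → 5 → 7 → 9 → 10 → 12 → 13 → 14).

Steps most likely to fail, each with a fallback:

**Step 5 (Algar–Flynn–Oyamada).** A 6'-alkoxy-2'-hydroxychalcone can divert to the aurone, so the flavonol yield may be poor. The fallback sets out from chalcone 7 and separates ring closure from C-3 oxygenation. Oxidative cyclisation of 7 with catalytic I2 in DMSO at 110 °C gives the flavone 5,7-bis(benzyloxy)-2-[4-(benzyloxy)-3-(methoxymethoxy)phenyl]-4H-chromen-4-one F1. Epoxidation of its C2=C3 bond with dimethyldioxirane in acetone–CH2Cl2 at 0 °C gives the racemic 2,3-epoxide 5,7-bis(benzyloxy)-2-[4-(benzyloxy)-3-(methoxymethoxy)phenyl]-2,3-epoxychroman-4-one F2. A trace of p-TsOH in CH2Cl2 isomerises F2 to the 3-hydroxyflavone, and the route is rejoined at compound 9.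

**Step 7 (bis-sulfation).** The enolic 3-OH may be sulfated incompletely, and the amphiphilic salt is hard to purify. The fallback sets out from 10 and uses a protected sulfate. Treatment of 10 with 2,2,2-trichloroethyl chlorosulfate, Et3N and DMAP in THF gives the neutral, silica-purifiable diester 5,7,4'-tri-O-benzylquercetin 3,3'-bis(2,2,2-trichloroethyl sulfate) F3. Reductive removal of both trichloroethyl groups with Zn dust and ammonium formate in MeOH gives diammonium 5,7,4'-tri-O-benzylquercetin 3,3'-bis(sulfate) F4. Treatment with 2 equiv of methanolic KOH and evaporation of the ammonia converts F4 into the dipotassium salt, and the route is rejoined at compound 12.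

**Step 1 (selective double benzylation).** Mono-, tri-O- and C-benzylated by-products can erode the yield. The fallback sets out from 1 and replaces partial protection with full protection followed by selective deprotection. Exhaustive benzylation (BnBr 3.5 equiv, K2CO3, DMF, 80 °C) gives 1-[2,4,6-tris(benzyloxy)phenyl]ethanone F5. Chelation-controlled cleavage of one benzyl ether ortho to the ketone with MgBr2·OEt2 in toluene–Et2O at reflux then gives the mono-phenol, and the route is rejoined at compound 2.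

## Further compounds

F1 | step 5 | 5,7-bis(benzyloxy)-2-[4-(benzyloxy)-3-(methoxymethoxy)phenyl]-4H-chromen-4-one | COCOc1cc(-c2cc(=O)c3c(OCc4ccccc4)cc(OCc4ccccc4)cc3o2)ccc1OCc1ccccc1
F2 | step 5 | 5,7-bis(benzyloxy)-2-[4-(benzyloxy)-3-(methoxymethoxy)phenyl]-2,3-epoxychroman-4-one (racemic) | COCOc1cc(C23OC2C(=O)c2c(OCc4ccccc4)cc(OCc4ccccc4)cc2O3)ccc1OCc1ccccc1
F3 | step 7 | 5,7,4'-tri-O-benzylquercetin 3,3'-bis(2,2,2-trichloroethyl sulfate) | O=c1c(OS(=O)(=O)OCC(Cl)(Cl)Cl)c(-c2ccc(OCc3ccccc3)c(OS(=O)(=O)OCC(Cl)(Cl)Cl)c2)oc2cc(OCc3ccccc3)cc(OCc3ccccc3)c12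
F4 | step 7 | diammonium 5,7,4'-tri-O-benzylquercetin 3,3'-bis(sulfate) | O=c1c(OS(=O)(=O)[O-])c(-c2ccc(OCc3ccccc3)c(OS(=O)(=O)[O-])c2)oc2cc(OCc3ccccc3)cc(OCc3ccccc3)c12.[NH4+].[NH4+]
F5 | step 1 | 1-[2,4,6-tris(benzyloxy)phenyl]ethanone | CC(=O)c1c(OCc2ccccc2)cc(OCc2ccccc2)cc1OCc1ccccc1
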